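The route disconnects the O1–C2 bond of the tetrahydrofuran (ring O1, C2–C5). Within that ring, C2 and the exocyclic carbinol C1′ carry their oxygens in an erythro relationship. This pattern arises when a C5 hydroxyl displaces, with inversion, the C2 end of a trans-epoxide spanning C1′ and C2. In one operation, tartrate-controlled epoxidation of an E allylic alcohol and in situ 5-exo closure set C1′ and C2 and form the 2,5-trans ring. The precursor is an acyclic syn-1,3-diol with a silyl ether on the future C3, a free hydroxyl on the future C5, the Z-chloroalkene and a protected propargylic alcohol.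

Key step: step 10

Assumption: the enol borinate made from a methyl ketone with (+)-Ipc2BCl is taken to add to the Si face of an aldehyde (the sense needed for the R carbinol of 14); should the sense prove opposite, (−)-Ipc2BCl is used in step 5 with no other change.

Abbreviations: TBS = tert-butyldimethylsilyl, TES = triethylsilyl, PMB = 4-methoxybenzyl, Ipc = isopinocampheyl, DIPT = diisopropyl tartrate, 9-BBN = 9-borabicyclo[3.3.1]nonane, CuTC = Cu(thiophene-2-carboxylate).

Step 1
Reactants: 1 propargyl alcohol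
Product: 2 4-methoxybenzyl propargyl ether
Conditions: NaH, PMBCl, n-Bu4NI (cat.), THF, 0 °C → rt
Reagents that add atoms: 4-methoxybenzyl chloride, COc1ccc(CCl)cc1
Why: Williamson etherification in which NaH deprotonates the hydroxyl (far more acidic than the alkyne C–H) and the alkoxide displaces benzylic chloride; the PMB ether is chosen because it can later be removed oxidatively in the presence of every silyl ether of the route.

Step 2
Reactants: 2 4-methoxybenzyl propargyl ether; 3 1,1,3-trichloropropene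
Product: 4 1-[(6,6-dichlorohex-5-en-2-yn-1-yloxy)methyl]-4-methoxybenzene
Conditions: CuI (cat.), K2CO3, n-Bu4NI (cat.), DMF, rt
Reagents that add atoms: none
Why: Copper-catalysed alkynylation of an allylic chloride, in which the copper acetylide substitutes the CH2Cl terminus (SN2) because attack at the dichlorinated alkene carbon is disfavoured, should give the skipped enyne with the 1,1-dichloroalkene intact.

Step 3
Reactants: 5 acrolein diethyl acetal; 4 dichloroenyne
Product: 8 (Z)-4-chloro-9-(4-methoxybenzyloxy)non-4-en-7-ynal, via alkylborane 6 (not isolated), via diethyl acetal 7 (not isolated)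
Conditions: 5, 9-BBN, THF, 0 °C → rt; then 4, Pd2(dba)3 (cat.), XantPhos, K3PO4 (aq.), THF, 65 °C; then 1 M HCl, THF, rt
Reagents that add atoms: water, O
Why: Anti-Markovnikov hydroboration followed by B-alkyl Suzuki–Miyaura coupling of the 1,1-dichloroalkene, in which zerovalent palladium inserts selectively into the less hindered C–Cl bond trans to the alkenyl substituent so that one alkylation with retention should give the Z-chloroalkene, after which dilute acid hydrolyses the acetal.

Step 4
Reactants: 9 (tert-butyldimethylsilyloxy)acetaldehyde; 10 1-(triphenylphosphoranylidene)propan-2-one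
Product: 11 (E)-5-(tert-butyldimethylsilyloxy)pent-3-en-2-one
Conditions: CH2Cl2, 40 °C
Reagents that add atoms: none
Why: Wittig olefination with a ketone-stabilised ylide, which should give the E enone.

Step 5
Reactants: 11 enone; 8 aldehyde
Product: 14 (2E,6R,9Z)-1-(TBSO)-9-chloro-6-hydroxy-14-(PMBO)tetradeca-2,9-dien-12-yn-4-one, via enol borinate 12 (not isolated), via boron aldolate 13 (not isolated)
Conditions: 11, (+)-Ipc2BCl, Et3N, Et2O, 0 °C; then 8, −78 → −20 °C; then H2O2, MeOH, pH 7 buffer, 0 °C
Reagents that add atoms: none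
Why: Boron aldol reaction in which Ipc2BCl/Et3N enolises the methyl group and the chiral enol borinate adds to the aldehyde through a cyclic transition state under reagent control, setting the future C5 carbinol as R; the minor enantiomer that this aldol class usually leaves becomes a separable diastereomer after step 7.

Step 6
Reactants: 14 β-hydroxy enone
Product: 15 6-O-triethylsilyl ether of 14
Conditions: TESCl, imidazole, CH2Cl2, 0 °C
Reagents that add atoms: chlorotriethylsilane, CC[Si](Cl)(CC)CC
Why: Mild silylation of the secondary alcohol; the labile TES group masks the future C5 oxygen only until step 9 and so keeps it distinct from the C3 oxygen made next.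

Step 7
Reactants: 15 β-silyloxy enone
Product: 16 (2E,4R,6R,9Z)-1-(TBSO)-9-chloro-14-(PMBO)-6-(TESO)tetradeca-2,9-dien-12-yn-4-ol
Conditions: (S)-Me-CBS (20 mol%), catecholborane, toluene, −78 °C
Reagents that add atoms: none
Why: CBS reduction in which the oxazaborolidine–borane complex binds the enone carbonyl with the alkenyl group as the large substituent and delivers hydride to one face, which should set the future C3 carbinol as R (1,3-syn to C5) under catalyst control, with 1,2-selectivity and without hydroboration of the alkyne at this temperature.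

Step 8
Reactants: 16 allylic alcohol
Product: 17 (2E,4R,6R,9Z)-1,4-bis(TBSO)-9-chloro-14-(PMBO)-6-(TESO)tetradeca-2,9-dien-12-yne
Conditions: TBSOTf, 2,6-lutidine, CH2Cl2, −78 °C
Reagents that add atoms: tert-butyldimethylsilyl triflate, CC(C)(C)[Si](C)(C)OS(=O)(=O)C(F)(F)F
Why: Silyl triflate silylation of the allylic alcohol installs the permanent C3 protecting group, which is stable to the conditions that later cleave TES and primary silyl ethers.

Step 9
Reactants: 17 tris(silyl) ether
Product: 18 (2E,4R,6R,9Z)-4-(TBSO)-9-chloro-14-(PMBO)tetradeca-2,9-dien-12-yne-1,6-diol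
Conditions: HF·pyridine, pyridine, THF, 0 °C
Reagents that add atoms: none
Why: Selective desilylation, since buffered HF·pyridine cleaves the primary TBS ether and the secondary TES ether much faster than the hindered secondary TBS ether, should release the allylic alcohol and the C5 hydroxyl only.

Step 10
Reactants: 18 E allylic alcohol with syn-1,3-diol mono-TBS ether
Product: 20 (R)-1-[(2R,3R,5R)-3-(TBSO)-5-[(3Z)-3-chloro-8-(PMBO)oct-3-en-6-yn-1-yl]oxolan-2-yl]ethane-1,2-diol, via epoxy alcohol 19 (not isolated)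
Conditions: Ti(OiPr)4 (1.1 equiv), D-(−)-DIPT (1.3 equiv), t-BuOOH, 4 Å MS, CH2Cl2, −20 °C; then 0 °C → rt
Reagents that add atoms: tert-butyl hydroperoxide, CC(C)(C)OO
Why: Ti(OiPr)4, the tartrate ester and the hydroperoxide assemble on the primary allylic alkoxide and deliver oxygen to a single face of the E alkene, giving trans-epoxy alcohol 19, which is not isolated because the titanium-bound epoxide is attacked at its carbon remote from CH2OH (the future C2) by the C5 hydroxyl in an SN2 displacement. The closest known reaction type is the Sharpless asymmetric epoxidation of a primary allylic alcohol followed by titanium- or acid-promoted intramolecular opening of the 2,3-epoxy alcohol at C3 by a tethered hydroxyl. The oxolane ring closes by a 5-exo-tet attack that forms O1–C2, preferred over the 6-endo path to C1′ because neither epoxide carbon carries a cation-stabilising group. C1′ is set by tartrate-controlled face selection and keeps that configuration, whereas C2 receives its oxygen on the same face and is then inverted by the ring closure, so the erythro C1′/C2 pair and the 2,3-cis, 2,5-trans ring follow from the E geometry and the existing C3 and C5 centres. The step needs reagent-controlled facial selectivity, which D-(−)-DIPT should impose over the modest bias of the C3 silyloxy centre, and exo regioselectivity, secured because the C5 hydroxyl is the only free internal nucleophile (the C3 oxygen is silylated) and sits four atoms from C2. The alkyne, the chloroalkene and the PMB ether carry no directing hydroxyl and should not react with the peroxide.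

Step 11
Reactants: 20 tetrahydrofuran diol
Product: 21 bis(triethylsilyl) ether of 20
Conditions: TESOTf, 2,6-lutidine, CH2Cl2, −78 °C
Reagents that add atoms: triethylsilyl triflate, CC[Si](CC)(CC)OS(=O)(=O)C(F)(F)F
Why: Silyl triflate silylation should cap both hydroxyls of the 1,2-diol, including the hindered C1′ carbinol.

Step 12
Reactants: 21 bis(triethylsilyl) ether
Product: 22 α-(triethylsilyloxy) aldehyde (CHO on C1′; ring centres as in 20)
Conditions: (COCl)2, DMSO, CH2Cl2, −78 → −40 °C; then Et3N, −78 → 0 °C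
Reagents that add atoms: none
Why: Swern oxidation applied directly to the silyl ether, in which the chlorosulfonium reagent cleaves a primary TES ether selectively and the alkoxysulfonium formed collapses to the aldehyde, should leave the secondary silyl ethers and the PMB ether untouched, and the cold addition of base limits epimerisation at C1′.

Step 13
Reactants: 22 aldehyde
Product: 23 1,1-dibromoalkene (Br2C=CH on C1′)
Conditions: CBr4, PPh3, Zn dust, CH2Cl2, rt; then 22, 0 °C
Reagents that add atoms: carbon tetrabromide, BrC(Br)(Br)Br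
Why: Corey–Fuchs (Ramirez) dibromoolefination with the preformed dibromomethylene ylide converts the aldehyde into the 1,1-dibromoalkene under essentially neutral conditions.

Step 14
Reactants: 23 1,1-dibromoalkene; 24 tert-butyl bromoacetate
Product: 26 tert-butyl (Z)-3-bromobut-3-enoate bearing the C1′(OTES)-tetrahydrofuran unit at C4, via zinc reagent 25 (not isolated)
Conditions: 24, Zn dust (TMSCl-activated), THF, rt; then 23, Pd(DPEphos)Cl2 (cat.), THF, rt
Reagents that add atoms: none
Why: Negishi coupling of a Reformatsky reagent with a 1,1-dibromoalkene, in which zerovalent palladium inserts into the less hindered C–Br bond trans to the C1′ substituent, should install the acetate unit trans to C1′ with retention and leave the bromide cis to C1′.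

Step 15
Reactants: 26 (Z)-bromoalkene
Product: 27 tert-butyl (E)-3-methylbut-3-enoate bearing the C1′(OTES)-tetrahydrofuran unit at C4
Conditions: Me2Zn, Pd(t-Bu3P)2 (cat.), THF, 0 °C → rt
Reagents that add atoms: dimethylzinc, C[Zn]C
Why: Second Negishi coupling, for which the bulky electron-rich Pd(t-Bu3P)2 catalyst is expected to give methylation with retention and hence the E trisubstituted alkene (methyl cis to C1′), the alkenyl chloride being far less reactive than the bromide at this temperature.

Step 16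
Reactants: 27 PMB ether
Product: 28 propargylic alcohol
Conditions: DDQ, CH2Cl2/pH 7 buffer, 0 °C
Reagents that add atoms: none
Why: Oxidative cleavage of the PMB ether by DDQ through the benzylic oxocarbenium ion, which water hydrolyses, should spare the silyl ethers, the tert-butyl ester and the alkenes.

Step 17
Reactants: 28 propargylic alcohol
Product: 29 (Z)-2-(tributylstannyl)alk-2-en-1-ol
Conditions: Bu3SnH, [Cp*RuCl]4 (cat.), CH2Cl2, rt
Reagents that add atoms: tributyltin hydride, CCCC[SnH](CCCC)CCCC
Why: Hydroxyl-directed ruthenium-catalysed trans-hydrostannation, in which hydrogen bonding of the propargylic OH to the Ru–Cl unit places tin on the alkyne carbon next to CH2OH and H and Sn add anti, should give the Z stannane with the carbon chain cis to tin, the geometry the E exocyclic alkene requires and that a syn hydrometalation would not give.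

Step 18
Reactants: 29 alkenylstannane; 30 ethyl (Z)-3-iodoacrylate
Product: 32 protected 5-alkylidene-5,6-dihydro-2H-pyran-2-one, via hydroxy dienoate 31 (not isolated)
Conditions: 30, Pd(PPh3)4 (cat.), CuTC, [n-Bu4N][Ph2PO2], DMF, rt; then PPTS (cat.), toluene, 40 °C
Reagents that add atoms: none
Why: Stille coupling with retention at both alkenyl partners (copper carboxylate-assisted, fluoride-free) should give the dienoate whose primary hydroxyl lies next to the cis ester, so that mild acid closes the six-membered lactone.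

Step 19
Reactants: 32 protected lactone
Product: 34 target acid, via trimethylsilyl ester 33 (not isolated)
Conditions: TMSOTf, 2,6-lutidine, CH2Cl2, 0 °C; then HF·pyridine, pyridine, THF, 0 °C → rt
Reagents that add atoms: none
Why: Silyl triflate-mediated cleavage of the tert-butyl ester (loss of isobutene) followed by global desilylation with HF·pyridine frees the acid and both hydroxyls under non-basic conditions, which should avoid conjugation of the β,γ-unsaturated acid and opening of the lactone.

Compound list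
1 | prop-2-yn-1-ol (propargyl alcohol) | OCC#C | starting material
2 | 1-methoxy-4-[(prop-2-yn-1-yloxy)methyl]benzene | C#CCOCc1ccc(OC)cc1 | intermediate
3 | 1,1,3-trichloroprop-1-ene | ClCC=C(Cl)Cl | starting material
4 | 1-{[(6,6-dichlorohex-5-en-2-yn-1-yl)oxy]methyl}-4-methoxybenzene | ClC(Cl)=CCC#CCOCc1ccc(OC)cc1 | intermediate
5 | 3,3-diethoxyprop-1-ene (acrolein diethyl acetal) | C=CC(OCC)OCC | starting material
6 | 9-(3,3-diethoxypropyl)-9-borabicyclo[3.3.1]nonane | CCOC(CCB1C2CCCC1CCC2)OCC | intermediate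
7 | (Z)-4-chloro-1,1-diethoxy-9-[(4-methoxybenzyl)oxy]non-4-en-7-yne | CCOC(CC/C(Cl)=C/CC#CCOCc1ccc(OC)cc1)OCC | intermediate
8 | (Z)-4-chloro-9-[(4-methoxybenzyl)oxy]non-4-en-7-ynal | O=CCC/C(Cl)=C/CC#CCOCc1ccc(OC)cc1 | intermediate
9 | 2-[(tert-butyldimethylsilyl)oxy]acetaldehyde | O=CCO[Si](C)(C)C(C)(C)C | starting material
10 | 1-(triphenylphosphoranylidene)propan-2-one | CC(=O)C=P(c1ccccc1)(c1ccccc1)c1ccccc1 | starting material
11 | (E)-5-[(tert-butyldimethylsilyl)oxy]pent-3-en-2-one | CC(=O)/C=C/CO[Si](C)(C)C(C)(C)C | intermediate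
12 | bis[(1S,2R,3S,5S)-isopinocampheyl]boron enolate of 11 (O-boryl 1,3-dien-2-olate, E alkene kept) | C=C(OB([C@H]1C[C@H]2C[C@@H]([C@@H]1C)C2(C)C)[C@H]1C[C@H]2C[C@@H]([C@@H]1C)C2(C)C)/C=C/CO[Si](C)(C)C(C)(C)C | intermediate
13 | O-[bis(isopinocampheyl)boryl] aldolate of 14 (6R) | CC(C)(C)[Si](C)(C)OC/C=C/C(=O)C[C@H](OB([C@H]1C[C@H]2C[C@@H]([C@@H]1C)C2(C)C)[C@H]1C[C@H]2C[C@@H]([C@@H]1C)C2(C)C)CC/C(Cl)=C/CC#CCOCc1ccc(OC)cc1 | intermediate
14 | (2E,6R,9Z)-1-[(tert-butyldimethylsilyl)oxy]-9-chloro-6-hydroxy-14-[(4-methoxybenzyl)oxy]tetradeca-2,9-dien-12-yn-4-one | CC(C)(C)[Si](C)(C)OC/C=C/C(=O)C[C@H](O)CC/C(Cl)=C/CC#CCOCc1ccc(OC)cc1 | intermediate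
15 | (2E,6R,9Z)-1-(TBSO)-9-chloro-14-(PMBO)-6-(TESO)tetradeca-2,9-dien-12-yn-4-one | CC(C)(C)[Si](C)(C)OC/C=C/C(=O)C[C@H](O[Si](CC)(CC)CC)CC/C(Cl)=C/CC#CCOCc1ccc(OC)cc1 | intermediate
16 | (2E,4R,6R,9Z)-1-(TBSO)-9-chloro-14-(PMBO)-6-(TESO)tetradeca-2,9-dien-12-yn-4-ol | CC(C)(C)[Si](C)(C)OC/C=C/[C@H](O)C[C@H](O[Si](CC)(CC)CC)CC/C(Cl)=C/CC#CCOCc1ccc(OC)cc1 | intermediate
17 | (2E,4R,6R,9Z)-1,4-bis(TBSO)-9-chloro-14-(PMBO)-6-(TESO)tetradeca-2,9-dien-12-yne | CC(C)(C)[Si](C)(C)OC/C=C/[C@H](O[Si](C)(C)C(C)(C)C)C[C@H](O[Si](CC)(CC)CC)CC/C(Cl)=C/CC#CCOCc1ccc(OC)cc1 | intermediate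
18 | (2E,4R,6R,9Z)-4-(TBSO)-9-chloro-14-(PMBO)tetradeca-2,9-dien-12-yne-1,6-diol (key-step precursor) | OC/C=C/[C@H](O[Si](C)(C)C(C)(C)C)C[C@H](O)CC/C(Cl)=C/CC#CCOCc1ccc(OC)cc1 | intermediate
19 | trans-2,3-epoxy alcohol of 18 (oxirane 2R,3S in epoxy-alcohol numbering; 4R,6R unchanged) | OC[C@H]1O[C@@H]1[C@H](O[Si](C)(C)C(C)(C)C)C[C@H](O)CC/C(Cl)=C/CC#CCOCc1ccc(OC)cc1 | intermediate
20 | (R)-1-[(2R,3R,5R)-3-(TBSO)-5-{(3Z)-3-chloro-8-[(4-methoxybenzyl)oxy]oct-3-en-6-yn-1-yl}oxolan-2-yl]ethane-1,2-diol (2,3-cis, 2,5-trans; key-step product) | OC[C@@H](O)[C@H]1O[C@H](CC/C(Cl)=C/CC#CCOCc2ccc(OC)cc2)C[C@H]1O[Si](C)(C)C(C)(C)C | intermediate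
21 | bis(triethylsilyl) ether of 20 (primary and C1′ oxygens as OTES; centres as in 20) | CC[Si](CC)(CC)OC[C@@H](O[Si](CC)(CC)CC)[C@H]1O[C@H](CC/C(Cl)=C/CC#CCOCc2ccc(OC)cc2)C[C@H]1O[Si](C)(C)C(C)(C)C | intermediate
22 | 2-(triethylsilyloxy)-2-(oxolan-2-yl)acetaldehyde derived from 21 (CHO on C1′; centres as in 20) | O=C[C@@H](O[Si](CC)(CC)CC)[C@H]1O[C@H](CC/C(Cl)=C/CC#CCOCc2ccc(OC)cc2)C[C@H]1O[Si](C)(C)C(C)(C)C | intermediate
23 | 1,1-dibromoalkene from 22 (Br2C=CH–C1′(OTES)–; centres as in 20) | BrC(Br)=C[C@@H](O[Si](CC)(CC)CC)[C@H]1O[C@H](CC/C(Cl)=C/CC#CCOCc2ccc(OC)cc2)C[C@H]1O[Si](C)(C)C(C)(C)C | intermediate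
24 | tert-butyl bromoacetate | BrCC(=O)OC(C)(C)C | starting material
25 | (2-tert-butoxy-2-oxoethyl)zinc bromide (Reformatsky reagent) | Br[Zn]CC(=O)OC(C)(C)C | intermediate
26 | tert-butyl (Z)-3-bromo-5-(triethylsilyloxy)-5-(oxolan-2-yl)pent-3-enoate (Br cis to C1′; centres as in 20) | Br/C(=C\[C@@H](O[Si](CC)(CC)CC)[C@H]1O[C@H](CC/C(Cl)=C/CC#CCOCc2ccc(OC)cc2)C[C@H]1O[Si](C)(C)C(C)(C)C)CC(=O)OC(C)(C)C | intermediate
27 | tert-butyl (E)-3-methyl-5-(triethylsilyloxy)-5-(oxolan-2-yl)pent-3-enoate with PMB-protected enyne side chain (centres as in 20) | C/C(=C\[C@@H](O[Si](CC)(CC)CC)[C@H]1O[C@H](CC/C(Cl)=C/CC#CCOCc2ccc(OC)cc2)C[C@H]1O[Si](C)(C)C(C)(C)C)CC(=O)OC(C)(C)C | intermediate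
28 | propargylic alcohol from 27 (side chain (3Z)-3-chloro-8-hydroxyoct-3-en-6-yn-1-yl) | C/C(=C\[C@@H](O[Si](CC)(CC)CC)[C@H]1O[C@H](CC/C(Cl)=C/CC#CCO)C[C@H]1O[Si](C)(C)C(C)(C)C)CC(=O)OC(C)(C)C | intermediate
29 | alkenylstannane from 28 (side chain (3Z,6Z)-3-chloro-8-hydroxy-7-(tributylstannyl)octa-3,6-dien-1-yl) | C/C(=C\[C@@H](O[Si](CC)(CC)CC)[C@H]1O[C@H](CC/C(Cl)=C/C/C=C(/CO)[Sn](CCCC)(CCCC)CCCC)C[C@H]1O[Si](C)(C)C(C)(C)C)CC(=O)OC(C)(C)C | intermediate
30 | ethyl (Z)-3-iodoacrylate | CCOC(=O)/C=C\I | starting material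
31 | hydroxy dienoate from 29 and 30 (ethyl (2Z)-4-(hydroxymethyl)penta-2,4-dienoate unit, chain cis to the acrylate arm) | C/C(=C\[C@@H](O[Si](CC)(CC)CC)[C@H]1O[C@H](CC/C(Cl)=C/C/C=C(/CO)\C=C/C(=O)OCC)C[C@H]1O[Si](C)(C)C(C)(C)C)CC(=O)OC(C)(C)C | intermediate
32 | tert-butyl ester, C1′ OTES, C3 OTBS derivative of the target (E-alkylidene dihydropyranone in place) | C/C(=C\[C@@H](O[Si](CC)(CC)CC)[C@H]1O[C@H](CC/C(Cl)=C/C/C=C2\C=CC(=O)OC2)C[C@H]1O[Si](C)(C)C(C)(C)C)CC(=O)OC(C)(C)C | intermediate
33 | trimethylsilyl ester analogue of 32 | C/C(=C\[C@@H](O[Si](CC)(CC)CC)[C@H]1O[C@H](CC/C(Cl)=C/C/C=C2\C=CC(=O)OC2)C[C@H]1O[Si](C)(C)C(C)(C)C)CC(=O)O[Si](C)(C)C | intermediate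
34 | (3E,5R)-5-[(2S,3R,5R)-5-[(3Z,6E)-3-chloro-6-(6-oxo-2H-pyran-3(6H)-ylidene)hex-3-en-1-yl]-3-hydroxyoxolan-2-yl]-5-hydroxy-3-methylpent-3-enoic acid | C/C(=C\[C@@H](O)[C@H]1O[C@H](CC/C(Cl)=C/C/C=C2\C=CC(=O)OC2)C[C@H]1O)CC(=O)O | target

Total step count: 19. Longest linear sequence: 18 steps (steps 1–3 and 5–19; step 4 is a one-step side branch).

Steps most likely to fail

The first is step 10. The free C5 hydroxyl may chelate titanium and erode facial selectivity, or the activated epoxide may be captured by isopropoxide or opened in the 6-endo sense. The fallback separates epoxidation from ring closure. It sets out from 18, which is silylated on both hydroxyls (TESOTf, 2,6-lutidine) to give the bis(triethylsilyl) ether F1. The primary silyl ether alone is cleaved (PPTS, MeOH, 0 °C) to the allylic alcohol F2. Catalytic Sharpless epoxidation with D-(−)-DIPT, now without any internal nucleophile, should give the isolable epoxy alcohol F3. Buffered HF·pyridine then frees the C5 hydroxyl (compound 19), and catalytic camphorsulfonic acid in CH2Cl2 closes the ring in a separate Brønsted acid step, which returns to the route at 20.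

The second is step 14. The oxidative addition may lose its trans-selectivity, both bromides may be substituted, or the bromoalkene may scramble its geometry. The fallback replaces the coupling by olefination and homologation and sets out from aldehyde 22. A Horner–Wadsworth–Emmons reaction with allyl 2-(diethoxyphosphoryl)propanoate (LiCl, DBU, MeCN) should give the allyl (E)-2-methylenoate F4. Deallylation (Pd(PPh3)4, morpholine) gives the (E)-2-methylenoic acid F5. Isobutyl chloroformate and N-methylmorpholine give the mixed anhydride F6, and TMSCHN2 converts it into the diazoketone F7. Wolff rearrangement (PhCO2Ag, Et3N, t-BuOH) completes an Arndt–Eistert homologation to the tert-butyl β,γ-unsaturated ester, which returns to the route at 27 with the alkene geometry fixed by the olefination.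

The third is step 18. The hindered alkenylstannane may undergo protodestannylation or transmetalate slowly, or palladium may ionise the allylic lactone. The fallback reverses the roles of the coupling partners and sets out from 29. Iododestannylation (I2, CH2Cl2, 0 °C) should give the (Z)-alkenyl iodide F8 with retention. Stille coupling with ethyl (Z)-3-(tributylstannyl)acrylate (Pd2(dba)3, AsPh3, DMF, rt) then gives the hydroxy dienoate 31 and, after PPTS, the lactone, which returns to the route at 32.

Further compounds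
F1 | step 10 | bis(triethylsilyl) ether of 18 (1-OTES, 6-OTES, 4-OTBS) | CC[Si](CC)(CC)OC/C=C/[C@H](O[Si](C)(C)C(C)(C)C)C[C@H](O[Si](CC)(CC)CC)CC/C(Cl)=C/CC#CCOCc1ccc(OC)cc1
F2 | step 10 | (2E,4R,6R,9Z)-4-(TBSO)-9-chloro-14-(PMBO)-6-(TESO)tetradeca-2,9-dien-12-yn-1-ol | OC/C=C/[C@H](O[Si](C)(C)C(C)(C)C)C[C@H](O[Si](CC)(CC)CC)CC/C(Cl)=C/CC#CCOCc1ccc(OC)cc1
F3 | step 10 | trans-2,3-epoxy alcohol of F2 (same oxirane configuration as 19; 6-OTES) | OC[C@H]1O[C@@H]1[C@H](O[Si](C)(C)C(C)(C)C)C[C@H](O[Si](CC)(CC)CC)CC/C(Cl)=C/CC#CCOCc1ccc(OC)cc1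
F4 | step 14 | allyl (E)-2-methyl-4-(triethylsilyloxy)-4-(oxolan-2-yl)but-2-enoate from 22 (centres as in 20) | C=CCOC(=O)/C(C)=C/[C@@H](O[Si](CC)(CC)CC)[C@H]1O[C@H](CC/C(Cl)=C/CC#CCOCc2ccc(OC)cc2)C[C@H]1O[Si](C)(C)C(C)(C)C
F5 | step 14 | (E)-2-methyl-4-(triethylsilyloxy)-4-(oxolan-2-yl)but-2-enoic acid from F4 | OC(=O)/C(C)=C/[C@@H](O[Si](CC)(CC)CC)[C@H]1O[C@H](CC/C(Cl)=C/CC#CCOCc2ccc(OC)cc2)C[C@H]1O[Si](C)(C)C(C)(C)C
F6 | step 14 | isobutyl carbonic mixed anhydride of F5 | CC(C)COC(=O)OC(=O)/C(C)=C/[C@@H](O[Si](CC)(CC)CC)[C@H]1O[C@H](CC/C(Cl)=C/CC#CCOCc2ccc(OC)cc2)C[C@H]1O[Si](C)(C)C(C)(C)C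
F7 | step 14 | α-diazoketone from F6 | [N-]=[N+]=CC(=O)/C(C)=C/[C@@H](O[Si](CC)(CC)CC)[C@H]1O[C@H](CC/C(Cl)=C/CC#CCOCc2ccc(OC)cc2)C[C@H]1O[Si](C)(C)C(C)(C)C
F8 | step 18 | (Z)-alkenyl iodide from 29 (iodine in place of tin) | C/C(=C\[C@@H](O[Si](CC)(CC)CC)[C@H]1O[C@H](CC/C(Cl)=C/C/C=C(/CO)I)C[C@H]1O[Si](C)(C)C(C)(C)C)CC(=O)OC(C)(C)C
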